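**Plan**

1. Retrosynthesis (lignan numbering): the two phenolic O–benzyl bonds and the O7′–Si bond are cut first, then the C7–H bond of the C7 carbinol (back to an aryl ketone masked as a 1,3-dithiane), then the C9–O bond of the tetrahydrofuran (back to a 1,4-diol and from there to a γ-alkoxy lactone), and last the two benzylic bonds C7–C8 and C7′–C8′ in one operation.
2. Enabling feature: C8 and C8′ are adjacent, trans carbons of the tetrahydrofuran ring; each carries one benzylic carbon (C7, C7′) and each is flanked by a ring OCH2 carbon (C9, C9′). This is the pattern of Cβ and Cα of a 5-alkoxybutenolide, whose acetal carbon becomes C9 and whose carbonyl carbon becomes C9′.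
3. Forward: the chain is joined first, by adding a lithiated aryl dithiane to (5R)-5-menthyloxybutenolide and trapping the enolate with O-benzylvanillin; no ring is formed there. The lactone is then reduced open (menthol leaves) and the only new ring, the tetrahydrofuran, is closed through a monotosylate before the dithiane is unmasked.
4. Stereochemistry: C8 from the menthyloxy acetal centre (attack anti to it), C8′ trans to the new C8 substituent, C7′ from the anti aldol of the ring-locked E enolate, C7 from an (R)-CBS reduction of the aryl ketone.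

Key step: step 4

Remark: C7, C8, C9 denote the dithiane-derived half and C7′, C8′, C9′ the aldehyde-derived half; Ar = 4-benzyloxy-3-methoxyphenyl, Men = (1R,2S,5R)-menthyl, TBS = tert-butyldimethylsilyl; O-benzylvanillin is taken as a catalogue compound.

**Route**

Step 1
Reactants: 1 4-benzyloxy-3-methoxybenzaldehyde (O-benzylvanillin); 2 propane-1,3-dithiol
Product: 3 2-(4-benzyloxy-3-methoxyphenyl)-1,3-dithiane
Conditions: BF3·OEt2 (0.2 equiv), CH2Cl2, 0 °C → rt
Reagents that add atoms: none
Why: Lewis-acid-catalysed dithioacetalisation of an aromatic aldehyde, driven by the stability of the six-membered S,S-acetal, under which the aryl benzyl ether should survive.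

Step 2
Reactants: 4 furfural
Product: 6 (±)-5-hydroxyfuran-2(5H)-one, via furfural endoperoxide 5 (not isolated)
Conditions: O2, hν (visible), rose bengal (cat.), MeOH, rt
Reagents that add atoms: oxygen, O=O
Why: Dye-sensitised photooxygenation, in which singlet oxygen adds [4+2] across C2/C5 of the furan and methanolysis of the formyl group of the endoperoxide expels methyl formate to leave the pseudo-acid (its stereocentre is reset in step 3).

Step 3
Reactants: 6 (±)-5-hydroxyfuran-2(5H)-one; 7 l-menthol
Product: 8 (5R)-5-[(1R,2S,5R)-menthyloxy]furan-2(5H)-one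
Conditions: CSA (cat.), toluene, reflux (Dean–Stark); crystallisation from petroleum ether, mother liquor re-equilibrated with acid and recrystallised
Reagents that add atoms: none
Why: Acid-catalysed acetalisation of the cyclic hemiacetal with azeotropic removal of water; the acetal carbon epimerises under the acid and the 5R diastereomer should crystallise selectively, so C5 is fixed relative to the menthyl stereocentres by crystallisation-driven enrichment.

Step 4
Reactants: 3 2-(4-benzyloxy-3-methoxyphenyl)-1,3-dithiane; 8 (5R)-5-menthyloxyfuran-2(5H)-one; 1 4-benzyloxy-3-methoxybenzaldehyde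
Product: 12 (3S,4R,5R)-3-[(R)-Ar(hydroxy)methyl]-4-(2-Ar-1,3-dithian-2-yl)-5-(menthyloxy)dihydrofuran-2(3H)-one, via 2-lithio-1,3-dithiane 9 (not isolated), via lithium lactone enolate 10 (not isolated), via lithium aldolate 11 (not isolated)
Conditions: 3, n-BuLi (1.05 equiv), THF, −78 → −20 °C; 8, THF, −78 °C; 1, THF, −78 °C; AcOH, −78 °C
Reagents that add atoms: none
Why: Deprotonation of 3 gives the sulfur-stabilised acyl anion equivalent 9, which adds in Michael fashion to C4 of 8 (C7–C8 bond) to give enolate 10; this attacks the aldehyde carbon of 1 through C3 (C7′–C8′ bond) and the aldolate 11 is protonated cold. The closest known reaction type is the three-component conjugate addition–aldol trapping of γ-alkoxybutenolides with lithiated dithianes; no ring is closed, the lactone ring of 8 being carried through unchanged. C4 (later C8) is controlled by the acetal centre C5, since the bulky nucleophile approaches the face opposite the menthyloxy group, and C3 (later C8′) is controlled by the new C4 substituent, the aldehyde adding anti to the dithianyl group so that the ring becomes trans,trans. C7′ is set in the aldol itself: the ring-locked E(O) enolate reacts through a chair-like Zimmerman–Traxler transition state with the aryl group equatorial, which should favour the anti (7′R) carbinol. The step needs 1,4- over 1,2-addition, secured by the soft, hindered 2-aryl dithiane anion in THF at low temperature, and kinetic control of the aldol, secured by quenching at −78 °C before retro-aldol equilibration. The C7′ selectivity is the least secure element, and the 7′S epimer, if formed, should be separable by chromatography at this stage.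

Step 5
Reactants: 12 aldol adduct
Product: 13 7′-O-TBS ether of 12
Conditions: TBSOTf (1.5 equiv), 2,6-lutidine (3 equiv), CH2Cl2, −78 → 0 °C
Reagents that add atoms: tert-butyldimethylsilyl trifluoromethanesulfonate, CC(C)(C)[Si](C)(C)OS(=O)(=O)C(F)(F)F
Why: O-silylation of a hindered secondary benzylic alcohol with a silyl triflate and a non-nucleophilic base, too weakly basic for retro-aldol or epimerisation, which masks O7′ so that it cannot take part in the later ring closure.

Step 6
Reactants: 13 silyl ether lactone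
Product: 14 (2R,3R)-2-[(R)-Ar(TBSO)methyl]-3-(2-Ar-1,3-dithian-2-yl)butane-1,4-diol
Conditions: LiAlH4 (3 equiv), THF, 0 °C → rt; Fieser work-up
Reagents that add atoms: none
Why: Hydride reduction of the lactone carbonyl opens the ring to a hemiacetal alkoxide at the former acetal carbon, which collapses to an aldehyde with loss of menthoxide and is reduced in turn, so that C9′ and C9 both arrive as CH2OH while dithiane, silyl ether, benzyl ethers and the C8/C8′ centres are untouched.

Step 7
Reactants: 14 1,4-diol
Product: 17 (3R,4R)-3-(2-Ar-1,3-dithian-2-yl)-4-[(R)-Ar(TBSO)methyl]tetrahydrofuran, via 9′-O-monotosylate 15 (not isolated), via 9-O-monotosylate 16 (not isolated)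
Conditions: TsCl (1.1 equiv), pyridine, DMAP (cat.), 0 °C → rt, then 60 °C
Reagents that add atoms: none
Why: Monosulfonylation of a primary 1,4-diol followed by intramolecular Williamson etherification (5-exo-tet SN2 by the remaining primary hydroxyl); the regioisomeric monotosylates 15 and 16 form in parallel and converge on the same ring, no stereocentre is involved, and neither benzylic position can compete because C7 is still a dithiane and O7′ is silylated.

Step 8
Reactants: 17 tetrahydrofuran dithiane
Product: 18 Ar [(3R,4R)-4-[(R)-Ar(TBSO)methyl]tetrahydrofuran-3-yl] ketone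
Conditions: HgCl2 (2.5 equiv), CaCO3 (5 equiv), MeCN–H2O (4:1), rt → 50 °C
Reagents that add atoms: water, O
Why: Thiophilic Hg(II)-promoted hydrolysis of the dithioacetal to the aryl ketone, buffered by CaCO3 so that silyl and benzyl ethers should survive, with C8 (now α to the ketone) already in the thermodynamically preferred trans arrangement.

Step 9
Reactants: 18 aryl ketone
Product: 19 (S)-Ar[(3R,4R)-4-[(R)-Ar(TBSO)methyl]tetrahydrofuran-3-yl]methanol
Conditions: (R)-Me-CBS (0.2 equiv), BH3·SMe2 (1.2 equiv), THF, −20 → 0 °C; MeOH, then H2O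
Reagents that add atoms: none
Why: Corey–Bakshi–Shibata reduction, in which the ketone binds to the (R)-oxazaborolidine–borane complex with the aryl group as the large substituent and hydride is delivered to the Re face of C7, which should give the 7S carbinol under catalyst control (the sense in which the (R)-catalyst gives (S)-1-arylalkanols).

Step 10
Reactants: 19 mono-silyl ether
Product: 20 (7S,7′R,8R,8′R)-4,4′-bis(benzyloxy)-3,3′-dimethoxy-9,9′-epoxylignane-7,7′-diol
Conditions: TBAF (1.5 equiv), THF, 0 °C → rt
Reagents that add atoms: none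
Why: Fluoride-mediated desilylation driven by the Si–F bond; with both phenols still benzylated no quinone methide pathway is open, so C7 and C7′ should keep their configuration.

Step 11
Reactants: 20 dibenzyl ether diol
Product: 21 (7S,7′R,8R,8′R)-3,3′-dimethoxy-9,9′-epoxylignane-4,4′,7,7′-tetrol (CNP0157038.2)
Conditions: H2 (1 atm), 10% Pd/C, EtOAc, rt, stopped at full conversion
Reagents that add atoms: none
Why: Catalytic hydrogenolysis of aryl benzyl ethers, which are cleaved much faster than secondary benzylic alcohols in a neutral aprotic medium, so both carbinols and all four stereocentres should remain.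

**Compound list**

1 | 4-benzyloxy-3-methoxybenzaldehyde (O-benzylvanillin) | COc1cc(C=O)ccc1OCc1ccccc1 | starting material
2 | propane-1,3-dithiol | SCCCS | starting material
3 | 2-(4-benzyloxy-3-methoxyphenyl)-1,3-dithiane | COc1cc(C2SCCCS2)ccc1OCc1ccccc1 | intermediate
4 | furfural | O=Cc1ccco1 | starting material
5 | furfural endoperoxide (2,3,7-trioxabicyclo[2.2.1]hept-5-ene-1-carbaldehyde, racemic) | O=CC12OOC(O1)C=C2 | intermediate (not isolated)
6 | (±)-5-hydroxyfuran-2(5H)-one | OC1OC(=O)C=C1 | intermediate
7 | l-menthol, (1R,2S,5R)-2-isopropyl-5-methylcyclohexanol | CC(C)[C@@H]1CC[C@@H](C)C[C@H]1O | starting material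
8 | (5R)-5-[(1R,2S,5R)-menthyloxy]furan-2(5H)-one | CC(C)[C@@H]1CC[C@@H](C)C[C@H]1O[C@@H]2OC(=O)C=C2 | intermediate
9 | 2-lithio-2-(4-benzyloxy-3-methoxyphenyl)-1,3-dithiane | [Li]C1(SCCCS1)c1ccc(OCc2ccccc2)c(OC)c1 | intermediate (not isolated)
10 | lithium (4R,5R)-4-(2-Ar-1,3-dithian-2-yl)-5-menthyloxy-4,5-dihydrofuran-2-olate | [Li]OC1=C[C@@H](C2(SCCCS2)c3ccc(OCc4ccccc4)c(OC)c3)[C@H](O[C@@H]5C[C@H](C)CC[C@H]5C(C)C)O1 | intermediate (not isolated)
11 | lithium alkoxide (O7′–Li) of 12 | O=C1O[C@@H](O[C@@H]2C[C@H](C)CC[C@H]2C(C)C)[C@H](C3(SCCCS3)c4ccc(OCc5ccccc5)c(OC)c4)[C@H]1[C@@H](O[Li])c6ccc(OCc7ccccc7)c(OC)c6 | intermediate (not isolated)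
12 | (3S,4R,5R)-3-[(R)-Ar(hydroxy)methyl]-4-(2-Ar-1,3-dithian-2-yl)-5-(menthyloxy)dihydrofuran-2(3H)-one | O=C1O[C@@H](O[C@@H]2C[C@H](C)CC[C@H]2C(C)C)[C@H](C3(SCCCS3)c4ccc(OCc5ccccc5)c(OC)c4)[C@H]1[C@@H](O)c6ccc(OCc7ccccc7)c(OC)c6 | intermediate
13 | 7′-O-TBS ether of 12 | O=C1O[C@@H](O[C@@H]2C[C@H](C)CC[C@H]2C(C)C)[C@H](C3(SCCCS3)c4ccc(OCc5ccccc5)c(OC)c4)[C@H]1[C@@H](O[Si](C)(C)C(C)(C)C)c6ccc(OCc7ccccc7)c(OC)c6 | intermediate
14 | (2R,3R)-2-[(R)-Ar(TBSO)methyl]-3-(2-Ar-1,3-dithian-2-yl)butane-1,4-diol | OC[C@H]([C@@H](O[Si](C)(C)C(C)(C)C)c1ccc(OCc2ccccc2)c(OC)c1)[C@H](CO)C3(SCCCS3)c4ccc(OCc5ccccc5)c(OC)c4 | intermediate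
15 | 9′-O-monotosylate of 14 (tosylate on the CH2 next to the silyloxy-bearing branch) | Cc1ccc(cc1)S(=O)(=O)OC[C@H]([C@@H](O[Si](C)(C)C(C)(C)C)c2ccc(OCc3ccccc3)c(OC)c2)[C@H](CO)C4(SCCCS4)c5ccc(OCc6ccccc6)c(OC)c5 | intermediate (not isolated)
16 | 9-O-monotosylate of 14 (tosylate on the CH2 next to the dithiane-bearing carbon) | OC[C@H]([C@@H](O[Si](C)(C)C(C)(C)C)c1ccc(OCc2ccccc2)c(OC)c1)[C@H](COS(=O)(=O)c3ccc(C)cc3)C4(SCCCS4)c5ccc(OCc6ccccc6)c(OC)c5 | intermediate (not isolated)
17 | (3R,4R)-3-(2-Ar-1,3-dithian-2-yl)-4-[(R)-Ar(TBSO)methyl]tetrahydrofuran | C1OC[C@H]([C@@H](O[Si](C)(C)C(C)(C)C)c2ccc(OCc3ccccc3)c(OC)c2)[C@H]1C4(SCCCS4)c5ccc(OCc6ccccc6)c(OC)c5 | intermediate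
18 | Ar [(3R,4R)-4-[(R)-Ar(TBSO)methyl]tetrahydrofuran-3-yl] ketone | C1OC[C@H]([C@@H](O[Si](C)(C)C(C)(C)C)c2ccc(OCc3ccccc3)c(OC)c2)[C@H]1C(=O)c4ccc(OCc5ccccc5)c(OC)c4 | intermediate
19 | (S)-Ar[(3R,4R)-4-[(R)-Ar(TBSO)methyl]tetrahydrofuran-3-yl]methanol | C1OC[C@H]([C@@H](O[Si](C)(C)C(C)(C)C)c2ccc(OCc3ccccc3)c(OC)c2)[C@H]1[C@H](O)c4ccc(OCc5ccccc5)c(OC)c4 | intermediate
20 | (7S,7′R,8R,8′R)-4,4′-bis(benzyloxy)-3,3′-dimethoxy-9,9′-epoxylignane-7,7′-diol | C1OC[C@H]([C@@H](O)c2ccc(OCc3ccccc3)c(OC)c2)[C@H]1[C@H](O)c4ccc(OCc5ccccc5)c(OC)c4 | intermediate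
21 | (7S,7′R,8R,8′R)-3,3′-dimethoxy-9,9′-epoxylignane-4,4′,7,7′-tetrol (CNP0157038.2) | COc1cc([C@@H](O)[C@H]2COC[C@@H]2[C@@H](O)c2ccc(O)c(OC)c2)ccc1O | target

**Step count and risks**

Total step count: 11. Longest linear sequence: 10 steps (furfural 4 to 21, steps 2–11); the dithiane branch (step 1) joins at step 4.

Steps most likely to fail:

Step 4. Facial discrimination at the aldehyde carbon in the aldol may be insufficient, or the aldolate may equilibrate by retro-aldol before the quench, so that the C7′ configuration is eroded. The fallback sets out from 12 as obtained from step 4 in admixture with its 7′S epimer F1 and returns at 12. The mixture is oxidised with SO3·pyridine, DMSO and iPr2NEt (Parikh–Doering, compatible with the dithiane) to the 3-aroyl lactone F2, in which C7′ is trigonal. F2 is then reduced under catalyst control with Me-CBS (enantiomer chosen for the required C7′ configuration) and catecholborane in toluene at −78 °C, which should deliver hydride to the Si face and regenerate the 7′R carbinol. The 3,4-trans arrangement is the thermodynamic one, so enolisation of F2 at C3 should do no harm.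

Step 9. The α-branched ring carbon may compete with the aryl group as the large substituent, or the existing centres may bias the ketone against the catalyst, so that facial selectivity at C7 is poor. The fallback sets out from 18 and returns at 19. Reduction with the enantiomeric (S)-Me-CBS catalyst, the matched pairing in that case, should give the 7R alcohol F3. This is inverted by a Mitsunobu reaction (4-nitrobenzoic acid, PPh3, DIAD, toluene, 0 °C) to the 7S 4-nitrobenzoate F4, and methanolysis (K2CO3, MeOH) releases 19.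

Step 11. Hydrogenolytic cleavage of the benzylic C7–O and C7′–O bonds may set in once the para-phenols are free, leading to over-reduction. The fallback sets out from 19 and returns at 21. The C7 hydroxyl is silylated (TBSOTf, 2,6-lutidine) to the 7,7′-bis-silyl ether F5. The benzyl ethers are then hydrogenolysed (H2, Pd/C, EtOAc) while both carbinol oxygens are masked, giving the bisphenol F6. Both silyl groups are removed last with TBAF buffered with AcOH in THF.

**Further compounds**

F1 | step 4 | 7′S epimer of 12 | O=C1O[C@@H](O[C@@H]2C[C@H](C)CC[C@H]2C(C)C)[C@H](C3(SCCCS3)c4ccc(OCc5ccccc5)c(OC)c4)[C@H]1[C@H](O)c6ccc(OCc7ccccc7)c(OC)c6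
F2 | step 4 | (3S,4R,5R)-3-(4-benzyloxy-3-methoxybenzoyl)-4-(2-Ar-1,3-dithian-2-yl)-5-(menthyloxy)dihydrofuran-2(3H)-one | O=C1O[C@@H](O[C@@H]2C[C@H](C)CC[C@H]2C(C)C)[C@H](C3(SCCCS3)c4ccc(OCc5ccccc5)c(OC)c4)[C@H]1C(=O)c6ccc(OCc7ccccc7)c(OC)c6
F3 | step 9 | 7R epimer of 19 | C1OC[C@H]([C@@H](O[Si](C)(C)C(C)(C)C)c2ccc(OCc3ccccc3)c(OC)c2)[C@H]1[C@@H](O)c4ccc(OCc5ccccc5)c(OC)c4
F4 | step 9 | 7S 4-nitrobenzoate of 19 | C1OC[C@H]([C@@H](O[Si](C)(C)C(C)(C)C)c2ccc(OCc3ccccc3)c(OC)c2)[C@H]1[C@H](OC(=O)c4ccc(cc4)[N+](=O)[O-])c5ccc(OCc6ccccc6)c(OC)c5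
F5 | step 11 | 7,7′-bis-O-TBS ether of 20 | C1OC[C@H]([C@@H](O[Si](C)(C)C(C)(C)C)c2ccc(OCc3ccccc3)c(OC)c2)[C@H]1[C@H](O[Si](C)(C)C(C)(C)C)c4ccc(OCc5ccccc5)c(OC)c4
F6 | step 11 | 7,7′-bis-O-TBS ether of 21 | C1OC[C@H]([C@@H](O[Si](C)(C)C(C)(C)C)c2ccc(O)c(OC)c2)[C@H]1[C@H](O[Si](C)(C)C(C)(C)C)c3ccc(O)c(OC)c3
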